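Numbering used below: in the flavanone half, O1, C2 (ketal carbon), C3 (methine), C4 (C=O), C4a, C8a, ring A and ring B. In the flavan half, O1'', C2'', O5'', O7'', C8'' and aromatic ring D.
Last disconnection: hydrogenolysis of five benzyl ethers. Key disconnection: the protected target goes back, in one acid-catalysed operation, to a 2-arylbenzofuran-3(2H)-one and a 7-hydroxy-8-formylflavan. The forward sequence is aldol bond C2–C3, loss of water to the ring D o-quinone methide, 1,2-shift of the C4 acyl carbon from C2 to C3, then ketal closure O7''–C2.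
Enabling feature: C3 is the benzylic carbon of ring D, ortho to O7'' and O1'' and para to O5'', so it is an o-quinone methide terminus. Its neighbour C2 carries O1 and ring B, so it is a latent flavylium-type cation. The charge can therefore pass from C3 to C2 by moving only the C4 acyl group, and O7'' then sits 1,5 to C2.
Fragment 1 comes from phloroglucinol and 4-hydroxyphenylacetic acid (deoxybenzoin, then α-bromination and O-alkylation). Fragment 2 comes from 2,4,6-trihydroxybenzaldehyde and 4'-(benzyloxy)acetophenone (chalcone, asymmetric transfer hydrogenation, Mitsunobu closure, C8 bromination and formylation).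
Ring order: furanone ring of fragment 1; pyran ring of the flavan; then, in one step, the chromanone ring (grown from the furanone ring) and the dihydrofuran ring.

Key step: step 13

Assumption: the sense of induction of the chiral acid in step 13 cannot be derived from a close model. The catalyst enantiomer is chosen so that the (2S,3S) series is formed.

Step 1
Reactants: 1 phloroglucinol; 2 4-hydroxyphenylacetic acid
Product: 3 2-(4-hydroxyphenyl)-1-(2,4,6-trihydroxyphenyl)ethan-1-one
Conditions: BF3·OEt2 (as solvent), 85 °C; then aq. NaOAc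
Reagents that add atoms: none
Why: Friedel–Crafts acylation of the symmetric, very nucleophilic triol should stop at monoacylation because the chelated ketone deactivates the ring.

Step 2
Reactants: 3 2-(4-hydroxyphenyl)-1-(2,4,6-trihydroxyphenyl)ethan-1-one
Product: 4 1-[2,4-bis(benzyloxy)-6-hydroxyphenyl]-2-[4-(benzyloxy)phenyl]ethan-1-one
Conditions: BnBr (3.0 equiv), K2CO3, acetone, reflux
Reagents that add atoms: benzyl bromide, BrCc1ccccc1
Why: Williamson ether synthesis; the last ortho phenol is hydrogen-bonded to the ketone, is the least nucleophilic and should stay free.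

Step 3
Reactants: 4 1-[2,4-bis(benzyloxy)-6-hydroxyphenyl]-2-[4-(benzyloxy)phenyl]ethan-1-one
Product: 6 4,6-bis(benzyloxy)-2-[4-(benzyloxy)phenyl]benzofuran-3(2H)-one (racemic, freely enolising), via α-bromo ketone 5 (not isolated)
Conditions: CuBr2 (2.1 equiv), EtOAc–CHCl3, reflux, filter; then NaOAc, EtOH, Ar, 60 °C
Reagents that add atoms: none
Why: Enol-selective α-bromination of the ketone followed by intramolecular Williamson displacement (5-exo-tet) is the standard coumaranone synthesis; the new centre is racemic and labile, which does not matter because 6 reacts through its achiral enol.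

Step 4
Reactants: 7 2,4,6-trihydroxybenzaldehyde
Product: 8 2,6-dihydroxy-4-(methoxymethoxy)benzaldehyde
Conditions: MOMCl (1.0 equiv), iPr2NEt, CH2Cl2–THF, 0 °C
Reagents that add atoms: chloromethyl methyl ether, COCCl
Why: O-alkylation (MOM acetal formation) should take place at the only non-chelated and most acidic phenol, para to the formyl group.

Step 5
Reactants: 8 2,6-dihydroxy-4-(methoxymethoxy)benzaldehyde
Product: 9 2-(benzyloxy)-6-hydroxy-4-(methoxymethoxy)benzaldehyde
Conditions: BnBr (1.0 equiv), K2CO3, DMF, rt
Reagents that add atoms: benzyl bromide, BrCc1ccccc1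
Why: Williamson ether synthesis on two equivalent ortho phenols; after the first alkylation the remaining phenol is firmly chelated and should resist a second one.

Step 6
Reactants: 9 2-(benzyloxy)-6-hydroxy-4-(methoxymethoxy)benzaldehyde; 10 4'-(benzyloxy)acetophenone
Product: 11 (E)-3-[2-(benzyloxy)-6-hydroxy-4-(methoxymethoxy)phenyl]-1-[4-(benzyloxy)phenyl]prop-2-en-1-one
Conditions: KOH, EtOH–H2O, 40 °C; then dilute HCl to pH 6
Reagents that add atoms: none
Why: Claisen–Schmidt condensation, the usual access to 2-hydroxychalcones; the E alkene is the thermodynamic product.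

Step 7
Reactants: 11 the (E)-2-hydroxychalcone
Product: 12 3-[2-(benzyloxy)-6-hydroxy-4-(methoxymethoxy)phenyl]-1-[4-(benzyloxy)phenyl]propan-1-one
Conditions: H2 (1 atm), Pd/C, Ph2S (cat.), EtOAc, rt
Reagents that add atoms: none
Why: Chemoselective catalytic hydrogenation; the sulfide-poisoned Pd/C should saturate the enone C=C and leave benzyl ethers and the aryl ketone untouched.

Step 8
Reactants: 12 the saturated ketone
Product: 13 (S)-3-(benzyloxy)-2-{3-[4-(benzyloxy)phenyl]-3-hydroxypropyl}-5-(methoxymethoxy)phenol
Conditions: RuCl[(S,S)-TsDPEN](p-cymene) (1 mol %), HCO2Na, H2O–EtOAc, 40 °C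
Reagents that add atoms: none
Why: Noyori-type asymmetric transfer hydrogenation of an aryl alkyl ketone; the (S,S) catalyst delivers hydride to the face that gives the (S)-carbinol, and the near-neutral formate medium avoids ionisation of the electron-rich benzylic alcohol.

Step 9
Reactants: 13 the (S)-carbinol
Product: 14 (R)-5-(benzyloxy)-2-[4-(benzyloxy)phenyl]-7-(methoxymethoxy)chromane
Conditions: PPh3, DIAD, THF, 0 °C
Reagents that add atoms: none
Why: Intramolecular Mitsunobu etherification (6-exo-tet SN2) by the only free phenol closes the pyran ring with inversion, (S)-carbinol to (R)-flavan.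

Step 10
Reactants: 14 the (R)-flavan
Product: 15 (R)-5-(benzyloxy)-2-[4-(benzyloxy)phenyl]-8-bromo-7-(methoxymethoxy)chromane
Conditions: NBS (1.0 equiv), CH2Cl2, −78 to −40 °C
Reagents that add atoms: N-bromosuccinimide, O=C1CCC(=O)N1Br
Why: Electrophilic aromatic bromination of ring D, by far the most activated ring; C8 lies next to the tied-back pyran oxygen and is more accessible than C6 between two free alkoxy groups, which is the site preference known for 5,7-di-O-alkylated flavans.

Step 11
Reactants: 15 the 8-bromoflavan
Product: 17 (R)-5-(benzyloxy)-2-[4-(benzyloxy)phenyl]-7-(methoxymethoxy)chromane-8-carbaldehyde, via aryllithium 16 (not isolated)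
Conditions: n-BuLi, THF, −78 °C; DMF, −78 °C to 0 °C; H2O
Reagents that add atoms: N,N-dimethylformamide, CN(C)C=O
Why: Bromine–lithium exchange, aided by chelation to the MOM group, and Bouveault-type formylation fix the carbon that becomes C3 at C8''.

Step 12
Reactants: 17 the MOM-protected aldehyde
Product: 18 (R)-5-(benzyloxy)-2-[4-(benzyloxy)phenyl]-7-hydroxychromane-8-carbaldehyde
Conditions: conc. HCl (cat.), MeOH–THF, 45 °C
Reagents that add atoms: none
Why: Acid-catalysed transacetalisation removes the MOM group ortho to the formyl group under conditions that benzyl ethers and the flavan C2''–O1'' bond (oxygen conjugated to the aldehyde, weakly basic) should survive.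

Step 13
Reactants: 6 4,6-bis(benzyloxy)-2-[4-(benzyloxy)phenyl]benzofuran-3(2H)-one; 18 (R)-5-(benzyloxy)-2-[4-(benzyloxy)phenyl]-7-hydroxychromane-8-carbaldehyde
Product: 21 5,7,4',5'',4'''-penta-O-benzyl ether of the target (2S,3S,2''R; cis-fused ketal), via aldol carbinol 19 (not isolated), via o-quinone methide 20 (not isolated)
Conditions: 3,3'-bis(2,4,6-triisopropylphenyl)-BINOL N-triflylphosphoramide (10 mol %, the enantiomer that gives 21), 4 Å MS, toluene–CH2Cl2, Ar, −20 °C to rt
Reagents that add atoms: none
Why: Proposed new method: the chiral acid activates the chelated aldehyde of 18 for attack by C2 of the enol of 6 (the C–C bond-forming event of the acid-catalysed salicylaldehyde/aryl ketone condensation used for flavylium salts) and, since C2 of carbinol 19 is quaternary, loss of water can only lead to the ring D o-quinone methide 20, held as its O7''-protonated ion pair with the catalyst anion. In 20 the C4 acyl carbon shifts from C2 to the electron-poor C3 (semipinacol-type 1,2-acyl shift), which inserts C3 into the five-membered furanone ring (C4, C4a, C8a, O1, C2) to give the six-membered chromanone ring and hands the charge to C2, where O1 and ring B hold it as a flavylium-like oxocarbenium ion. The closest known reaction types are the Lewis acid induced 1,2-acyl shift of α,β-epoxy ketones to 1,3-dicarbonyl compounds and the chiral phosphoric acid catalysed pinacol rearrangement that runs through hydrogen-bonded quinone methide type ion pairs. The dihydrofuran ring closes by 5-exo-trig attack of O7'' on the C2 oxocarbenium ion, while the chromanone ring is not closed but grown by the shift. C3 is set in the shift by the chiral anion, which is bound to O7''–H and shields one face of planar C3 (the aldol step is reversible and the C2 centre of 19 is erased, so both epimers of 19 drain through the faster ion pair), and C2 follows from C3 because only the cis-fused 5/6 ketal is geometrically possible, the remote C2'' centre taking no part. The step needs acyl instead of aryl or aryloxy migration, which is secured because only departure of the acyl group leaves a cation flanked by both O1 and the p-benzyloxyphenyl ring, closure by O7'' alone, which is secured because O1'' is locked in the pyran ring and O5'' is benzylated, and capture of C2 before H3 is lost to the flavone, which is favoured by the 1,5-placed phenol, the weakly basic medium and the low temperature.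

Step 14
Reactants: 21 the pentabenzyl ether
Product: 22 target CNP0179743.1, (2S,3S,2''R)
Conditions: H2 (1 atm), Pd(OH)2/C, THF–MeOH, rt
Reagents that add atoms: none
Why: Neutral catalytic hydrogenolysis of the five aryl benzyl ethers, as practised on benzylated flavans and doubly linked flavonoid ketals, should spare the diaryl ketal, the pyran C2''–O bond and the vinylogous-ester-like C4 ketone, and touches no stereocentre.

Compound list
1 | phloroglucinol | Oc1cc(O)cc(O)c1 | starting material
2 | 4-hydroxyphenylacetic acid | OC(=O)Cc1ccc(O)cc1 | starting material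
3 | 2-(4-hydroxyphenyl)-1-(2,4,6-trihydroxyphenyl)ethan-1-one | O=C(Cc1ccc(O)cc1)c1c(O)cc(O)cc1O | intermediate
4 | 1-[2,4-bis(benzyloxy)-6-hydroxyphenyl]-2-[4-(benzyloxy)phenyl]ethan-1-one | O=C(Cc1ccc(OCc2ccccc2)cc1)c1c(O)cc(OCc2ccccc2)cc1OCc1ccccc1 | intermediate
5 | 1-[2,4-bis(benzyloxy)-6-hydroxyphenyl]-2-[4-(benzyloxy)phenyl]-2-bromoethan-1-one (racemic, not isolated) | O=C(C(Br)c1ccc(OCc2ccccc2)cc1)c1c(O)cc(OCc2ccccc2)cc1OCc1ccccc1 | intermediate
6 | 4,6-bis(benzyloxy)-2-[4-(benzyloxy)phenyl]benzofuran-3(2H)-one (racemic) | O=C1C(c2ccc(OCc3ccccc3)cc2)Oc2cc(OCc3ccccc3)cc(OCc3ccccc3)c12 | intermediate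
7 | 2,4,6-trihydroxybenzaldehyde | O=Cc1c(O)cc(O)cc1O | starting material
8 | 2,6-dihydroxy-4-(methoxymethoxy)benzaldehyde | O=Cc1c(O)cc(OCOC)cc1O | intermediate
9 | 2-(benzyloxy)-6-hydroxy-4-(methoxymethoxy)benzaldehyde | O=Cc1c(O)cc(OCOC)cc1OCc1ccccc1 | intermediate
10 | 4'-(benzyloxy)acetophenone | CC(=O)c1ccc(OCc2ccccc2)cc1 | starting material
11 | (E)-3-[2-(benzyloxy)-6-hydroxy-4-(methoxymethoxy)phenyl]-1-[4-(benzyloxy)phenyl]prop-2-en-1-one | O=C(/C=C/c1c(O)cc(OCOC)cc1OCc1ccccc1)c1ccc(OCc2ccccc2)cc1 | intermediate
12 | 3-[2-(benzyloxy)-6-hydroxy-4-(methoxymethoxy)phenyl]-1-[4-(benzyloxy)phenyl]propan-1-one | O=C(CCc1c(O)cc(OCOC)cc1OCc1ccccc1)c1ccc(OCc2ccccc2)cc1 | intermediate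
13 | (S)-3-(benzyloxy)-2-{3-[4-(benzyloxy)phenyl]-3-hydroxypropyl}-5-(methoxymethoxy)phenol | O[C@@H](CCc1c(O)cc(OCOC)cc1OCc1ccccc1)c1ccc(OCc2ccccc2)cc1 | intermediate
14 | (R)-5-(benzyloxy)-2-[4-(benzyloxy)phenyl]-7-(methoxymethoxy)chromane | COCOc1cc(OCc2ccccc2)c2c(c1)O[C@@H](c1ccc(OCc3ccccc3)cc1)CC2 | intermediate
15 | (R)-5-(benzyloxy)-2-[4-(benzyloxy)phenyl]-8-bromo-7-(methoxymethoxy)chromane | COCOc1cc(OCc2ccccc2)c2c(c1Br)O[C@@H](c1ccc(OCc3ccccc3)cc1)CC2 | intermediate
16 | (R)-8-lithio-5-(benzyloxy)-2-[4-(benzyloxy)phenyl]-7-(methoxymethoxy)chromane (not isolated) | COCOc1cc(OCc2ccccc2)c2c(c1[Li])O[C@@H](c1ccc(OCc3ccccc3)cc1)CC2 | intermediate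
17 | (R)-5-(benzyloxy)-2-[4-(benzyloxy)phenyl]-7-(methoxymethoxy)chromane-8-carbaldehyde | COCOc1cc(OCc2ccccc2)c2c(c1C=O)O[C@@H](c1ccc(OCc3ccccc3)cc1)CC2 | intermediate
18 | (R)-5-(benzyloxy)-2-[4-(benzyloxy)phenyl]-7-hydroxychromane-8-carbaldehyde | O=Cc1c(O)cc(OCc2ccccc2)c2c1O[C@@H](c1ccc(OCc3ccccc3)cc1)CC2 | intermediate
19 | 4,6-bis(benzyloxy)-2-[4-(benzyloxy)phenyl]-2-{hydroxy[(2R)-5-(benzyloxy)-2-(4-benzyloxyphenyl)-7-hydroxychroman-8-yl]methyl}benzofuran-3(2H)-one (epimers at the two new centres, not isolated) | O=C1c2c(OCc3ccccc3)cc(OCc3ccccc3)cc2OC1(c1ccc(OCc2ccccc2)cc1)C(O)c1c(O)cc(OCc2ccccc2)c2c1O[C@@H](c1ccc(OCc3ccccc3)cc1)CC2 | intermediate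
20 | ring D o-quinone methide: the (2R)-5-(benzyloxy)-2-(4-benzyloxyphenyl)-7-oxo-3,4-dihydro-2H-chromen-8(7H)-ylidene unit joined through the exocyclic CH to C2 of the benzofuranone (not isolated) | O=C1c2c(OCc3ccccc3)cc(OCc3ccccc3)cc2OC1(c1ccc(OCc2ccccc2)cc1)C=C1C(=O)C=C(OCc2ccccc2)C2=C1O[C@@H](c1ccc(OCc3ccccc3)cc1)CC2 | intermediate
21 | (2S,3S,2''R)-5,7,4',5'',4'''-penta-O-benzyl ether of the target | O=C1c2c(OCc3ccccc3)cc(OCc3ccccc3)cc2O[C@@]2(c3ccc(OCc4ccccc4)cc3)Oc3cc(OCc4ccccc4)c4c(c3[C@@H]12)O[C@@H](c1ccc(OCc2ccccc2)cc1)CC4 | intermediate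
22 | CNP0179743.1, (2S,3S,2''R); chromanone cis-fused at C2–C3 to the dihydrofuran ring on the (2R)-flavan | O=C1c2c(O)cc(O)cc2O[C@@]2(c3ccc(O)cc3)Oc3cc(O)c4c(c3[C@@H]12)O[C@@H](c1ccc(O)cc1)CC4 | target

Total step count: 14. Longest linear sequence: 11 steps (7 to 22, steps 4–14).

Steps most likely to fail

1. Step 13. The hindered, electron-rich partners may combine too slowly under a chiral acid of moderate strength. The face selection in the shift may be poor, or H3 may be lost after the shift.
The fallback sets out from 6 and 17 and comes back at 21. Union and rearrangement are separated and chiral catalysis is given up.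
Compound 6 is deprotonated (LiHMDS, THF, −78 °C) and added to the MOM-protected aldehyde 17. The lithium aldolate is trapped with Ac2O as the aldol acetate F1, which shuts off the retro-aldol path.
BF3·OEt2 (CH2Cl2, −78 to −20 °C), the classical promoter of 1,2-acyl shifts in α,β-epoxy ketones, then ionises the trialkoxybenzylic acetate. The acyl shift enlarges the ring, and the MOM ether oxygen O7'' captures C2 and gives up its methoxymethyl group to acetate.
This should give 21 beside the (2R,3R,2''R) diastereomer F2. Because of the flavan centre the two are diastereomers and are parted by chromatography.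

2. Step 10. The site selectivity between C8 and C6 may be poor.
The fallback sets out from 7 and comes back at 18. It fixes the substitution pattern by symmetry instead of by selectivity.
Selective para O-benzylation of 7 (BnBr 1.0 equiv, K2CO3, DMF) gives the symmetric 4-(benzyloxy)-2,6-dihydroxybenzaldehyde F3.
Heating F3 with paraformaldehyde and 4-benzyloxystyrene (NaOAc, AcOH, 80 °C) is a three-component o-quinone methide hetero-Diels–Alder reaction. It builds the pyran ring at one of the two equivalent free ring positions, using the neighbouring free phenol as the only possible ring oxygen.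
The racemic 8-formyl-7-hydroxyflavan F4 then forms with the formyl group necessarily at C8.
Preparative chromatography on a chiral stationary phase gives 18 and sets aside the (S)-enantiomer F5.

3. Step 14. Over-reduction may occur (cleavage of the benzylic C–O bonds of the ketal or of the pyran ring), or the ketal may open on the catalyst surface.
The fallback sets out from 21 and comes back at 22. It is a non-reductive debenzylation with BCl3 and pentamethylbenzene as cation scavenger (CH2Cl2, −78 °C, MeOH quench), a Lewis acid dealkylation instead of a hydrogenolysis. It makes no new compound F0.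

Further compounds
F1 | step 13 | aldol acetate: [4,6-bis(benzyloxy)-2-(4-benzyloxyphenyl)-3-oxo-2,3-dihydrobenzofuran-2-yl][(2R)-5-(benzyloxy)-2-(4-benzyloxyphenyl)-7-(methoxymethoxy)chroman-8-yl]methyl acetate (epimer mixture) | O=C1c2c(OCc3ccccc3)cc(OCc3ccccc3)cc2OC1(c1ccc(OCc2ccccc2)cc1)C(OC(C)=O)c1c(OCOC)cc(OCc2ccccc2)c2c1O[C@@H](c1ccc(OCc3ccccc3)cc1)CC2
F2 | step 13 | (2R,3R,2''R) diastereomer of 21 | O=C1c2c(OCc3ccccc3)cc(OCc3ccccc3)cc2O[C@]2(c3ccc(OCc4ccccc4)cc3)Oc3cc(OCc4ccccc4)c4c(c3[C@H]12)O[C@@H](c1ccc(OCc2ccccc2)cc1)CC4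
F3 | step 10 | 4-(benzyloxy)-2,6-dihydroxybenzaldehyde | O=Cc1c(O)cc(OCc2ccccc2)cc1O
F4 | step 10 | racemic 5-(benzyloxy)-2-[4-(benzyloxy)phenyl]-7-hydroxychromane-8-carbaldehyde | O=Cc1c(O)cc(OCc2ccccc2)c2c1OC(c1ccc(OCc3ccccc3)cc1)CC2
F5 | step 10 | (S)-5-(benzyloxy)-2-[4-(benzyloxy)phenyl]-7-hydroxychromane-8-carbaldehyde | O=Cc1c(O)cc(OCc2ccccc2)c2c1O[C@H](c1ccc(OCc3ccccc3)cc1)CC2
F0 | step 14 | none | none
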